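The route rests on cutting O1–C8a, C4–C4a and O1–C2 in both chromanone halves. It exploits the ortho relationship on ring A between the ether oxygen O1 (at C8a) and the ketone carbon C4 (at C4a), with O7 para to C4a: exactly what an aryne leaves when a carboxylate adds and its acyl group shifts to the neighbouring carbon. In one operation, step 7 should join an (E,E)-bis(arylidene)succinic acid, which already holds C2–C3–C4, the C3–C3'' bond and both B rings, to two chlorine-steered arynes and close both pyranone rings with their four stereocentres. Base-mediated crystallization then selects the meso isomer, and the benzyl ethers and both directing chlorines leave together by hydrogenolysis.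

Key step: step 7

Remark: the target is the achiral meso isomer (2S,3R,2''R,3''S) with both rings 2,3-trans, so no absolute stereocontrol is needed. All four phenols are carried as benzyl ethers, so that one neutral hydrogenolysis removes them together with both chlorines and no Lewis-acid dealkylation is needed after the stereocentres are set. Compound 15 is a mixture of two diastereomers and its SMILES is therefore written without stereodescriptors. Flavanone numbering is used (O1, C2, C3, C4, C4a, C5–C8, C8a; doubly primed locants for the second half).

Step 1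
Reactants: 1 4-(benzyloxy)phenol
Product: 2 4-(benzyloxy)-2-chlorophenol
Conditions: SO2Cl2 (1.0 equiv), CH2Cl2, 0 °C to rt
Reagents that add atoms: sulfuryl chloride, O=S(=O)(Cl)Cl
Why: Electrophilic aromatic chlorination with one equivalent of sulfuryl chloride should take a position ortho to the free hydroxyl group, the strongest director on a ring whose para position is blocked, without touching the benzyl ether.

Step 2
Reactants: 2 4-(benzyloxy)-2-chlorophenol
Product: 3 4-(benzyloxy)-2-bromo-6-chlorophenol
Conditions: NBS, MeCN, 0 °C to rt, dark
Reagents that add atoms: N-bromosuccinimide, O=C1CCC(=O)N1Br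
Why: Electrophilic aromatic bromination with NBS should fill the remaining position ortho to the hydroxyl group, which is more activated than the two positions ortho to the benzyloxy group.

Step 3
Reactants: 3 4-(benzyloxy)-2-bromo-6-chlorophenol
Product: 6 4-(benzyloxy)-2-chloro-6-(trimethylsilyl)phenyl trifluoromethanesulfonate, via aryl trimethylsilyl ether 4 (not isolated), via lithium 2-silylphenoxide 5 (not isolated)
Conditions: HMDS, THF, 70 °C, evaporate; n-BuLi, THF, −78 °C; Tf2O, −78 °C to rt
Reagents that add atoms: hexamethyldisilazane, C[Si](C)(C)N[Si](C)(C)C; trifluoromethanesulfonic anhydride, O=S(=O)(OS(=O)(=O)C(F)(F)F)C(F)(F)F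
Why: O-silylation, bromine–lithium exchange (much faster at −78 °C than any reaction at the C–Cl bond or the benzyl ether), anionic 1,3-shift of silicon from oxygen to carbon (retro-Brook rearrangement) and O-triflation of the resulting phenoxide form the standard one-flask entry to o-silylaryl triflates.

Step 4
Reactants: 7 diethyl succinate; 8 4-(benzyloxy)benzaldehyde
Product: 9 (E)-4-[4-(benzyloxy)phenyl]-3-(ethoxycarbonyl)but-3-enoic acid
Conditions: t-BuOK, t-BuOH, reflux; aq HCl
Reagents that add atoms: none
Why: The Stobbe condensation (aldol addition, lactonization to the paraconate ester and base-induced ring opening) should give the half-ester with the E alkene, in which the aryl group lies trans to the ester.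

Step 5
Reactants: 9 (E)-4-[4-(benzyloxy)phenyl]-3-(ethoxycarbonyl)but-3-enoic acid
Product: 10 diethyl (E)-2-[4-(benzyloxy)benzylidene]succinate
Conditions: EtI, K2CO3, DMF, rt
Reagents that add atoms: iodoethane, CCI
Why: SN2 O-alkylation of the carboxylate regenerates a diester, which a second Stobbe condensation requires, under non-acidic conditions that leave the alkene position and the benzyl ether alone.

Step 6
Reactants: 10 diethyl (E)-2-[4-(benzyloxy)benzylidene]succinate; 8 4-(benzyloxy)benzaldehyde
Product: 12 (2E,3E)-2,3-bis[4-(benzyloxy)benzylidene]succinic acid, via bis(arylidene)succinic monoethyl ester 11 (not isolated)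
Conditions: t-BuOK, t-BuOH, reflux; then KOH, EtOH–H2O, reflux; aq HCl; crystallization
Reagents that add atoms: potassium hydroxide, [K+].[OH-]
Why: A second Stobbe condensation at the remaining methylene group should install the second arylidene unit with E geometry, and saponification of the half-ester salt in the same flask gives the diacid, which crystallization should free from minor alkene isomers (the alkene geometry is erased in step 7 in any case).

Step 7
Reactants: 12 (2E,3E)-2,3-bis[4-(benzyloxy)benzylidene]succinic acid; 6 4-(benzyloxy)-2-chloro-6-(trimethylsilyl)phenyl trifluoromethanesulfonate (slight excess over two equivalents)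
Product: 15 7,7'',4',4'''-tetrakis(benzyloxy)-5,5''-dichloro-3,3''-biflavanone as a mixture of its two trans,trans diastereomers (meso plus racemic C2-symmetric), via 5-(benzyloxy)-3-chlorobenzyne 13 (not isolated), via bis(2'-hydroxychalcone) 14 (not isolated)
Conditions: CsF (excess), THF, 125 °C, sealed tube
Reagents that add atoms: none
Why: Proposed new method: fluoride frees aryne 13 from 6 and each carboxylate of 12 adds to the aryne carbon remote from chlorine, because the inductively withdrawing chlorine next to the triple bond (and the ring distortion it imposes) places the developing aryl anion beside it; that anion attacks its own ester carbonyl through a four-membered transition state and the ring opens to the o-acyl phenoxide of 14, which makes O1–C8a and C4–C4a and leaves benzyloxy at C7 and chlorine at C5. The closest known reaction type is the formal insertion of an aryne into the C–O bond of a carboxylic acid to give an o-hydroxyaryl ketone, here to be used twice on a dienedioic acid and followed in the same pot by the chalcone-to-flavanone isomerization. Each pyranone ring closes by 6-endo-trig oxa-Michael addition of the phenoxide to C2, and the resulting enolate is protonated at C3 by the acid protons held as hydrogen fluoride, so the equation needs no external proton source. C2, C3, C2'' and C3'' are set under thermodynamic control (reversible oxa-Michael addition, enolizable C3), which should place the aryl group and the C3 substituent trans and equatorial in each ring, helped by the peri chlorine, which twists the open chalcone and favours the closed form. The step needs regioselectivity at the aryne, secured by the chlorine of 13, and an acyl shift faster than protonation of the aryl anion, favoured by hot aprotic THF. Nothing in the substrate controls how the two halves relate, so 15 is expected as a mixture of the meso and the C2-symmetric trans,trans diastereomers, which step 8 converges on the meso form.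

Step 8
Reactants: 15 7,7'',4',4'''-tetrakis(benzyloxy)-5,5''-dichloro-3,3''-biflavanone (mixture of the two trans,trans diastereomers)
Product: 16 meso-(2S,3R,2''R,3''S)-7,7'',4',4'''-tetrakis(benzyloxy)-5,5''-dichloro-3,3''-biflavanone
Conditions: DBU (cat.), EtOH–toluene, 70 °C to 20 °C, seeding, filtration; mother liquor re-equilibrated
Reagents that add atoms: none
Why: Base-mediated flavanone–chalcone equilibration (reversible E1cB ring opening through the C3 enolate to the 2'-hydroxychalcone and oxa-Michael re-closure) resets C2 and C3 of one half at a time while keeping each ring trans, so the two diastereomers interconvert in solution and crystallization of the centrosymmetric meso form should drain the equilibrium (crystallization-induced diastereomer transformation), which fixes the configuration of one half relative to the other.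

Step 9
Reactants: 16 meso-(2S,3R,2''R,3''S)-7,7'',4',4'''-tetrakis(benzyloxy)-5,5''-dichloro-3,3''-biflavanone
Product: 17 meso-(2S,3R,2''R,3''S)-7,7'',4',4'''-tetrahydroxy-3,3''-biflavanone (target, CNP0231820.1)
Conditions: H2 (1 atm), Pd/C, NaOAc, THF–MeOH, rt
Reagents that add atoms: none
Why: Palladium-catalysed hydrogenolysis should cleave the four aryl benzyl ethers and, with acetate taking up the hydrogen chloride, both aryl C–Cl bonds (hydrodechlorination), while the buffered conditions at room temperature leave the four stereocentres alone, since exchange of the meso for the C2-symmetric form would require opening of a pyranone ring.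

Compound list
1 | 4-(benzyloxy)phenol | Oc1ccc(OCc2ccccc2)cc1 | starting material
2 | 4-(benzyloxy)-2-chlorophenol | Oc1ccc(OCc2ccccc2)cc1Cl | intermediate
3 | 4-(benzyloxy)-2-bromo-6-chlorophenol | Oc1c(Br)cc(OCc2ccccc2)cc1Cl | intermediate
4 | [4-(benzyloxy)-2-bromo-6-chlorophenoxy]trimethylsilane | C[Si](C)(C)Oc1c(Br)cc(OCc2ccccc2)cc1Cl | intermediate (not isolated)
5 | lithium 4-(benzyloxy)-2-chloro-6-(trimethylsilyl)phenolate | [Li+].[O-]c1c(Cl)cc(OCc2ccccc2)cc1[Si](C)(C)C | intermediate (not isolated)
6 | 4-(benzyloxy)-2-chloro-6-(trimethylsilyl)phenyl trifluoromethanesulfonate | C[Si](C)(C)c1cc(OCc2ccccc2)cc(Cl)c1OS(=O)(=O)C(F)(F)F | intermediate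
7 | diethyl succinate | CCOC(=O)CCC(=O)OCC | starting material
8 | 4-(benzyloxy)benzaldehyde | O=Cc1ccc(OCc2ccccc2)cc1 | starting material
9 | (E)-4-[4-(benzyloxy)phenyl]-3-(ethoxycarbonyl)but-3-enoic acid | CCOC(=O)/C(=C/c1ccc(OCc2ccccc2)cc1)CC(=O)O | intermediate
10 | diethyl (E)-2-[4-(benzyloxy)benzylidene]succinate | CCOC(=O)/C(=C/c1ccc(OCc2ccccc2)cc1)CC(=O)OCC | intermediate
11 | (2E,3E)-2,3-bis[4-(benzyloxy)benzylidene]succinic acid monoethyl ester (formed as its potassium salt) | CCOC(=O)/C(=C/c1ccc(OCc2ccccc2)cc1)/C(=C\c1ccc(OCc2ccccc2)cc1)C(=O)O | intermediate (not isolated)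
12 | (2E,3E)-2,3-bis[4-(benzyloxy)benzylidene]succinic acid | OC(=O)/C(=C/c1ccc(OCc2ccccc2)cc1)/C(=C\c1ccc(OCc2ccccc2)cc1)C(=O)O | intermediate (precursor of the key step)
13 | 5-(benzyloxy)-3-chlorobenzyne | ClC1=CC(OCc2ccccc2)=CC#C1 | intermediate (not isolated)
14 | (2E,3E)-1,4-bis[4-(benzyloxy)-2-chloro-6-hydroxyphenyl]-2,3-bis[4-(benzyloxy)benzylidene]butane-1,4-dione (formed as its bis-phenoxide) | O=C(c1c(O)cc(OCc2ccccc2)cc1Cl)/C(=C/c1ccc(OCc2ccccc2)cc1)/C(=C\c1ccc(OCc2ccccc2)cc1)C(=O)c1c(O)cc(OCc2ccccc2)cc1Cl | intermediate (not isolated)
15 | 7,7'',4',4'''-tetrakis(benzyloxy)-5,5''-dichloro-3,3''-biflavanone, mixture of the meso and the racemic C2-symmetric trans,trans diastereomers (drawn without stereodescriptors) | O=C1c2c(Cl)cc(OCc3ccccc3)cc2OC(c2ccc(OCc3ccccc3)cc2)C1C1C(=O)c2c(Cl)cc(OCc3ccccc3)cc2OC1c1ccc(OCc2ccccc2)cc1 | intermediate (product of the key step)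
16 | meso-(2S,3R,2''R,3''S)-7,7'',4',4'''-tetrakis(benzyloxy)-5,5''-dichloro-3,3''-biflavanone (trans,trans) | O=C1c2c(Cl)cc(OCc3ccccc3)cc2O[C@H](c2ccc(OCc3ccccc3)cc2)[C@H]1[C@@H]1C(=O)c2c(Cl)cc(OCc3ccccc3)cc2O[C@H]1c1ccc(OCc2ccccc2)cc1 | intermediate
17 | meso-(2S,3R,2''R,3''S)-7,7'',4',4'''-tetrahydroxy-3,3''-biflavanone (trans,trans) | O=C1c2ccc(O)cc2O[C@H](c2ccc(O)cc2)[C@H]1[C@@H]1C(=O)c2ccc(O)cc2O[C@H]1c1ccc(O)cc1 | target

Total step count: 9 (steps 1–3 aryne precursor, steps 4–6 diacid, steps 7–9 union and end game).
Longest linear sequence: 6 steps (1, 2, 3, 7, 8, 9 or 4, 5, 6, 7, 8, 9).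

Steps most likely to fail

Step 7 (proposed new method). The double insertion may stall or divert in several ways: hydrogen fluoride may protonate the ortho aryl anion before the acyl shift, which stops at the aryl ester; the ortho-chloroaryl anion may lose chloride; excess aryne may arylate the phenoxide or the C3 enolate; the second insertion may be slow on the hindered monoadduct. The fallback sets out from diacid 12 and comes back to the route at target 17, using only known reactions. Steglich esterification of 12 with commercial 2-bromo-5-methoxyphenol (EDC·HCl, DMAP, CH2Cl2) should give bis(2-bromo-5-methoxyphenyl) (2E,3E)-2,3-bis[4-(benzyloxy)benzylidene]succinate F1. Bromine–lithium exchange with t-BuLi in THF at −100 °C makes the same kind of ortho-metallated aryl ester, now regiodefined by the bromine, and the anionic Fries rearrangement should then give (2E,3E)-2,3-bis[4-(benzyloxy)benzylidene]-1,4-bis(2-hydroxy-4-methoxyphenyl)butane-1,4-dione F2. NaOAc in refluxing EtOH should close both rings by oxa-Michael addition to the trans,trans biflavanones, namely the C2-symmetric 4',4'''-bis(benzyloxy)-7,7''-dimethoxy-3,3''-biflavanone F3 together with its meso isomer. Base equilibration with crystallization as in step 8 should converge these on meso-4',4'''-bis(benzyloxy)-7,7''-dimethoxy-3,3''-biflavanone F4, and BBr3 in CH2Cl2 (−78 to 0 °C) then cleaves the methyl and benzyl ethers to give 17.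

Step 8. Crystallization may fail to discriminate between the diastereomers, or ring opening may be too slow for the stereocentres of one half to invert, so that the solid stays a mixture. The fallback sets out from 15 and comes back at 16. It replaces dynamic crystallization by separation and recycling: chromatography on silica should separate 16 from rac-(2S,3R,2''S,3''R)-7,7'',4',4'''-tetrakis(benzyloxy)-5,5''-dichloro-3,3''-biflavanone F5, and F5 is re-equilibrated in solution (DBU, toluene, 80 °C) to the diastereomer mixture and separated again.

Step 9. Hydrodechlorination may remain incomplete, or the benzylic C2–O1 bond may be opened reductively (or by base followed by alkene reduction) to a dihydrochalcone. The fallback sets out from 16 and comes back at 17 without hydrogen gas. Pd(OAc)2 (cat.), polymethylhydrosiloxane and aqueous KF in THF at rt should remove both chlorines by hydride transfer, giving meso-7,7'',4',4'''-tetrakis(benzyloxy)-3,3''-biflavanone F6. BCl3 with pentamethylbenzene in CH2Cl2 at −78 °C then cleaves the four benzyl ethers without reduction to give 17.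

Further compounds
F1 | step 7 | bis(2-bromo-5-methoxyphenyl) (2E,3E)-2,3-bis[4-(benzyloxy)benzylidene]succinate | COc1ccc(Br)c(OC(=O)/C(=C/c2ccc(OCc3ccccc3)cc2)/C(=C\c2ccc(OCc3ccccc3)cc2)C(=O)Oc2cc(OC)ccc2Br)c1
F2 | step 7 | (2E,3E)-2,3-bis[4-(benzyloxy)benzylidene]-1,4-bis(2-hydroxy-4-methoxyphenyl)butane-1,4-dione | O=C(c1ccc(OC)cc1O)/C(=C/c1ccc(OCc2ccccc2)cc1)/C(=C\c1ccc(OCc2ccccc2)cc1)C(=O)c1ccc(OC)cc1O
F3 | step 7 | rac-(2S,3R,2''S,3''R)-4',4'''-bis(benzyloxy)-7,7''-dimethoxy-3,3''-biflavanone (C2-symmetric trans,trans, one enantiomer drawn) | O=C1c2ccc(OC)cc2O[C@H](c2ccc(OCc3ccccc3)cc2)[C@H]1[C@H]1C(=O)c2ccc(OC)cc2O[C@@H]1c1ccc(OCc2ccccc2)cc1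
F4 | step 7 | meso-(2S,3R,2''R,3''S)-4',4'''-bis(benzyloxy)-7,7''-dimethoxy-3,3''-biflavanone | O=C1c2ccc(OC)cc2O[C@H](c2ccc(OCc3ccccc3)cc2)[C@H]1[C@@H]1C(=O)c2ccc(OC)cc2O[C@H]1c1ccc(OCc2ccccc2)cc1
F5 | step 8 | rac-(2S,3R,2''S,3''R)-7,7'',4',4'''-tetrakis(benzyloxy)-5,5''-dichloro-3,3''-biflavanone (C2-symmetric trans,trans, one enantiomer drawn) | O=C1c2c(Cl)cc(OCc3ccccc3)cc2O[C@H](c2ccc(OCc3ccccc3)cc2)[C@H]1[C@H]1C(=O)c2c(Cl)cc(OCc3ccccc3)cc2O[C@@H]1c1ccc(OCc2ccccc2)cc1
F6 | step 9 | meso-(2S,3R,2''R,3''S)-7,7'',4',4'''-tetrakis(benzyloxy)-3,3''-biflavanone | O=C1c2ccc(OCc3ccccc3)cc2O[C@H](c2ccc(OCc3ccccc3)cc2)[C@H]1[C@@H]1C(=O)c2ccc(OCc3ccccc3)cc2O[C@H]1c1ccc(OCc2ccccc2)cc1
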